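**Retrosynthetic overview**

1. The strategy rests on ring B (C3a, C4, C5, C6, C7, C7a): a resorcinol ring whose C3a carries the C3 arm between the oxygens on C4 and C7a (O1) and whose C6, para to C3a, carries the styryl carbon. A silyloxyalkyne and a 3-substituted cyclobutenone give exactly this pattern on annulation, so ring B is built last, around a C3 stereocentre that already exists.
2. Disconnections: stilbene C=C (Horner–Wadsworth–Emmons) and the aryl methyl ethers; O1–C2 (acid ionisation of a C2 methyl ether, trans closure by either ring B phenol); ring B (C3a–C4 and C7–C7a by the benzannulation); alkyne from an aldehyde; C2–C3 by an Evans syn aldol of a 3,5-dimethoxyphenylacetyl imide with the C7' aldehyde of the second dihydrobenzofuran.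
3. That aldehyde comes from the same triad: Evans aldol with 2,4-dimethoxybenzaldehyde, silyloxyalkyne, benzannulation with cyclobut-2-en-1-one (benzo ring C3a'–C7a'), magnesium-directed ortho-formylation (C7' carbon) and acid closure of O1'–C2'.
4. Ring order: benzo ring of the second dihydrobenzofuran, its dihydrofuran ring, ring B, first dihydrofuran ring. C3 and C3' come from (R)-4-benzyloxazolidinone; C2 and C2' from thermodynamically controlled trans closure.

Key step: step 22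

Remark: Q denotes the (2S,3S)-2-(2,4-dimethoxyphenyl)-3-(3,5-dimethoxyphenyl)-4-methoxy-2,3-dihydro-1-benzofuran-7-yl group; the arylacetyl boron enolates are assumed to follow the usual Evans syn facial sense, and the configuration at C2 and C2' of the open-chain intermediates is immaterial because both centres are ionised before ring closure.

**Route**

Step 1
Reactants: 1 3,5-dimethoxyphenylacetic acid; 2 (R)-4-benzyl-1,3-oxazolidin-2-one
Product: 4 (4R)-4-benzyl-3-[(3,5-dimethoxyphenyl)acetyl]-1,3-oxazolidin-2-one, via mixed pivalic anhydride 3 (not isolated)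
Conditions: t-BuCOCl, Et3N, THF, −20 °C; then LiCl, 2, −20 °C → rt
Reagents that add atoms: none
Why: N-acylation of the oxazolidinone by a mixed anhydride under LiCl/Et3N activation is the standard entry to Evans imides and creates no stereocentre.

Step 2
Reactants: 5 tert-butyldimethyl(prop-2-yn-1-yloxy)silane; 6 trichloroacetyl chloride
Product: 8 4,4-dichloro-3-({[tert-butyl(dimethyl)silyl]oxy}methyl)cyclobut-2-en-1-one, via dichloroketene 7 (not isolated)
Conditions: Zn–Cu couple, Et2O/DME, rt, slow addition of 6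
Reagents that add atoms: none
Why: [2+2] cycloaddition of dichloroketene with a terminal alkyne, in which the terminal carbon bonds to the ketene carbonyl carbon and so places the silyloxymethyl group on C3 of the cyclobutenone.

Step 3
Reactants: 8
Product: 9 3-({[tert-butyl(dimethyl)silyl]oxy}methyl)cyclobut-2-en-1-one
Conditions: Zn dust, TMEDA, AcOH, EtOH, 0 °C → rt
Reagents that add atoms: none
Why: Zinc reduces both C–Cl bonds of the α,α-dichloroketone, and the amine-buffered acid should prevent over-reduction of the enone and loss of the silyl ether.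

Step 4
Reactants: 10 3-oxocyclobutane-1-carboxylic acid
Product: 11 3-bromocyclobutan-1-one
Conditions: HgO, Br2, MgSO4, CH2Cl2, reflux
Reagents that add atoms: bromine, BrBr
Why: Cristol–Firth variant of the Hunsdiecker bromodecarboxylation, which proceeds through the acyl hypobromite and an alkyl radical.

Step 5
Reactants: 11
Product: 12 cyclobut-2-en-1-one
Conditions: n-Bu3N, rt; vacuum transfer into a −78 °C trap; kept as a cold toluene solution
Reagents that add atoms: none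
Why: E1cB dehydrobromination of the β-bromo ketone by a non-nucleophilic amine, with the volatile enone removed from the base as it forms.

Step 6
Reactants: 4 (4R)-4-benzyl-3-[(3,5-dimethoxyphenyl)acetyl]-1,3-oxazolidin-2-one; 13 2,4-dimethoxybenzaldehyde
Product: 16 (4R)-4-benzyl-3-[(2R,3R)-3-(2,4-dimethoxyphenyl)-2-(3,5-dimethoxyphenyl)-3-hydroxypropanoyl]-1,3-oxazolidin-2-one, via dibutylboron enolate 14 (not isolated), via dibutylboron aldolate 15 (not isolated)
Conditions: n-Bu2BOTf, i-Pr2NEt, CH2Cl2, −78 → 0 °C; 13, −78 → 0 °C; pH 7 buffer, MeOH, 30% H2O2, 0 °C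
Reagents that add atoms: none
Why: Evans syn aldol, in which the (Z)-boron enolate 14 reacts through a closed Zimmerman–Traxler chair on the face away from the benzyl group of the auxiliary and so sets the α-carbon (future C3', 2R here) and the carbinol carbon (future C2') syn; only the former has to last.

Step 7
Reactants: 16
Product: 17 (4R)-4-benzyl-3-[(2R,3R)-3-{[tert-butyl(dimethyl)silyl]oxy}-3-(2,4-dimethoxyphenyl)-2-(3,5-dimethoxyphenyl)propanoyl]-1,3-oxazolidin-2-one
Conditions: t-BuMe2SiOTf, 2,6-lutidine, CH2Cl2, −78 → 0 °C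
Reagents that add atoms: tert-butyldimethylsilyl triflate, CC(C)(C)[Si](C)(C)OS(=O)(=O)C(F)(F)F
Why: Silylation with a silyl triflate and a hindered pyridine avoids retro-aldol cleavage; a silyl ether is used here instead of a methyl ether so that the magnesium-mediated formylation of step 13 does not meet an easily ionised benzylic methyl ether beside a phenoxide.

Step 8
Reactants: 17
Product: 18 (2S,3R)-3-{[tert-butyl(dimethyl)silyl]oxy}-3-(2,4-dimethoxyphenyl)-2-(3,5-dimethoxyphenyl)propan-1-ol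
Conditions: LiBH4, MeOH (2 equiv), THF, 0 °C
Reagents that add atoms: none
Why: Reductive removal of the Evans auxiliary, in which hydride attacks the exocyclic imide carbonyl to give the primary alcohol and recovered 2 while leaving the α-aryl stereocentre alone (the descriptor changes only through CIP priorities).

Step 9
Reactants: 18
Product: 19 (2R,3R)-3-{[tert-butyl(dimethyl)silyl]oxy}-3-(2,4-dimethoxyphenyl)-2-(3,5-dimethoxyphenyl)propanal
Conditions: Dess–Martin periodinane, NaHCO3, CH2Cl2, 0 °C → rt; used at once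
Reagents that add atoms: none
Why: Dess–Martin oxidation under bicarbonate buffer is non-basic, so the acidic C–H next to the new aldehyde should not epimerise.

Step 10
Reactants: 19
Product: 20 tert-butyl{[(1R,2R)-4,4-dibromo-1-(2,4-dimethoxyphenyl)-2-(3,5-dimethoxyphenyl)but-3-en-1-yl]oxy}dimethylsilane
Conditions: CBr4, PPh3, 2,6-lutidine, CH2Cl2, 0 °C
Reagents that add atoms: carbon tetrabromide, BrC(Br)(Br)Br
Why: First stage of the Corey–Fuchs reaction (Wittig olefination with the dibromomethylene ylide), which is fast at 0 °C and needs no base stronger than 2,6-lutidine, so the stereocentre and the β-silyloxy group should survive.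

Step 11
Reactants: 20
Product: 23 tert-butyl{[(1R,2S)-1-(2,4-dimethoxyphenyl)-2-(3,5-dimethoxyphenyl)-4-{[tri(propan-2-yl)silyl]oxy}but-3-yn-1-yl]oxy}dimethylsilane, via lithium acetylide 21 (not isolated), via lithium ynolate 22 (not isolated)
Conditions: n-BuLi (2.1 equiv), THF, −78 °C; LiOOt-Bu (from t-BuOOH and LiN(SiMe3)2, THF, −78 °C), −78 → 0 °C; i-Pr3SiOTf, −78 → 0 °C
Reagents that add atoms: lithium tert-butyl peroxide, [Li]OOC(C)(C)C; triisopropylsilyl triflate, CC(C)[Si](OS(=O)(=O)C(F)(F)F)(C(C)C)C(C)C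
Why: The second Corey–Fuchs stage (Br/Li exchange, Fritsch–Buttenberg–Wiechell shift, deprotonation) gives acetylide 21, electrophilic oxygen transfer from the lithium peroxide (Julia ynolate synthesis) gives ynolate 22, and the hard silyl triflate traps it on oxygen.

Step 12
Reactants: 23 silyloxyalkyne; 12 cyclobut-2-en-1-one
Product: 28 2-[(1S,2R)-2-{[tert-butyl(dimethyl)silyl]oxy}-2-(2,4-dimethoxyphenyl)-1-(3,5-dimethoxyphenyl)ethyl]-3-{[tri(propan-2-yl)silyl]oxy}phenol, via vinylketene 24 (not isolated), via vinylcyclobutenone 25 (not isolated), via dienylketene 26 (not isolated), via cyclohexadienone 27 (not isolated)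
Conditions: 12 (3 equiv), toluene, sealed tube, 80 °C, then 110 °C
Reagents that add atoms: none
Why: Danheiser benzannulation, in which 12 opens to 24, the arm-bearing alkyne carbon bonds to the ketene carbonyl carbon in a [2+2] addition to give 25, and 4π opening to 26, 6π closure to 27 and tautomerisation build the benzo ring with the free hydroxyl and the silyloxy group flanking C3a' and three free CH positions.

Step 13
Reactants: 28
Product: 30 3-[(1S,2R)-2-{[tert-butyl(dimethyl)silyl]oxy}-2-(2,4-dimethoxyphenyl)-1-(3,5-dimethoxyphenyl)ethyl]-2-hydroxy-4-{[tri(propan-2-yl)silyl]oxy}benzaldehyde, via hydroxymethylphenol 29 (not isolated)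
Conditions: MgCl2, Et3N, (CH2O)n, THF, reflux
Reagents that add atoms: formaldehyde (from paraformaldehyde), C=O
Why: Casnati–Skattebøl ortho-formylation, in which the magnesium phenoxide delivers formaldehyde to its only free ortho carbon (future C7') and 29 passes hydride to a second formaldehyde, so the aldehyde appears next to the future O1' while the phenol-free methoxy rings stay untouched.

Step 14
Reactants: 30
Product: 32 (2S,3S)-2-(2,4-dimethoxyphenyl)-3-(3,5-dimethoxyphenyl)-4-{[tri(propan-2-yl)silyl]oxy}-2,3-dihydro-1-benzofuran-7-carbaldehyde, via benzylic cation 31 (not isolated)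
Conditions: CF3CO2H, CH2Cl2, 0 °C
Reagents that add atoms: none
Why: Acid ionises the 2,4-dimethoxybenzylic silyl ether (SN1) to cation 31, which the neighbouring phenol captures in a 5-exo closure of O1'–C2' (the silylated oxygen cannot compete); C2' is set trans to the C3' aryl group because attack anti to it is preferred and, the C2'–O bond being reversible under acid, the more stable trans isomer accumulates.

Step 15
Reactants: 32
Product: 34 (2S,3S)-2-(2,4-dimethoxyphenyl)-3-(3,5-dimethoxyphenyl)-4-methoxy-2,3-dihydro-1-benzofuran-7-carbaldehyde (Q–CHO), via caesium phenoxide 33 (not isolated)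
Conditions: CsF, MeI, DMF, rt
Reagents that add atoms: iodomethane, CI
Why: Fluoride cleaves the aryl silyl ether and the phenoxide 33 is methylated in the same flask (desilylative Williamson etherification), the non-enolisable aldehyde and both stereocentres being inert.

Step 16
Reactants: 4 (4R)-4-benzyl-3-[(3,5-dimethoxyphenyl)acetyl]-1,3-oxazolidin-2-one; 34 aldehyde Q–CHO
Product: 37 (4R)-4-benzyl-3-[(2R,3R)-2-(3,5-dimethoxyphenyl)-3-hydroxy-3-Q-propanoyl]-1,3-oxazolidin-2-one, via diethylboron enolate 35 (not isolated), via diethylboron aldolate 36 (not isolated)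
Conditions: Et2BOTf, i-Pr2NEt, CH2Cl2, −78 → 0 °C; 34, −78 → 0 °C; pH 7 buffer, MeOH, 30% H2O2, 0 °C
Reagents that add atoms: none
Why: Second Evans syn aldol, here through the (Z)-diethylboron enolate 35 and the same closed chair transition state, in which the auxiliary is expected to override the resident stereocentres of 34 and set the new α-carbon (C3, 2R here) and carbinol carbon (C2); the ethanol that the diethylboryl group leaves after oxidative work-up is easily removed from the heavy adduct.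

Step 17
Reactants: 37
Product: 38 (4R)-4-benzyl-3-[(2R,3R)-2-(3,5-dimethoxyphenyl)-3-methoxy-3-Q-propanoyl]-1,3-oxazolidin-2-one
Conditions: Me3OBF4, 1,8-bis(dimethylamino)naphthalene, 4 Å MS, CH2Cl2, 0 °C → rt
Reagents that add atoms: trimethyloxonium tetrafluoroborate, C[O+](C)C.F[B-](F)(F)F
Why: Methylation with Meerwein's salt and a non-nucleophilic proton scavenger etherifies β-hydroxy imides without retro-aldol or epimerisation; the small methyl ether keeps the later alkyne accessible and is the leaving group of step 24.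

Step 18
Reactants: 38
Product: 39 (2S,3R)-2-(3,5-dimethoxyphenyl)-3-methoxy-3-Q-propan-1-ol
Conditions: LiBH4, MeOH (2 equiv), THF, 0 °C
Reagents that add atoms: none
Why: Reductive cleavage of the imide at the exocyclic carbonyl, as in step 8, with recovery of 2 and no change at C3.

Step 19
Reactants: 39
Product: 40 (2R,3R)-2-(3,5-dimethoxyphenyl)-3-methoxy-3-Q-propanal
Conditions: Dess–Martin periodinane, NaHCO3, CH2Cl2, 0 °C → rt; used at once
Reagents that add atoms: none
Why: Buffered Dess–Martin oxidation, as in step 9, gives the epimerisable α-aryl aldehyde without base.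

Step 20
Reactants: 40
Product: 41 (3R,4R)-1,1-dibromo-3-(3,5-dimethoxyphenyl)-4-methoxy-4-Q-but-1-ene
Conditions: CBr4, PPh3, 2,6-lutidine, CH2Cl2, 0 °C
Reagents that add atoms: carbon tetrabromide, BrC(Br)(Br)Br
Why: Corey–Fuchs dibromoolefination as in step 10, where the lutidine buffer should also protect the acid-labile C2 methyl ether and the dihydrofuran.

Step 21
Reactants: 41
Product: 44 {[(3S,4R)-3-(3,5-dimethoxyphenyl)-4-methoxy-4-Q-but-1-yn-1-yl]oxy}tri(propan-2-yl)silane, via lithium acetylide 42 (not isolated), via lithium ynolate 43 (not isolated)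
Conditions: n-BuLi (2.05 equiv), THF, −78 °C; LiOOt-Bu (from t-BuOOH and LiN(SiMe3)2, THF, −78 °C), −78 → 0 °C; i-Pr3SiOTf, −78 → 0 °C
Reagents that add atoms: lithium tert-butyl peroxide, [Li]OOC(C)(C)C; triisopropylsilyl triflate, CC(C)[Si](OS(=O)(=O)C(F)(F)F)(C(C)C)C(C)C
Why: Same Corey–Fuchs/Julia ynolate/O-silylation sequence as in step 11; exchange and acetylide formation at −78 °C are faster than removal of the propargylic C3–H, so C3 (S in 44 through the CIP change) should be kept.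

Step 22
Reactants: 44 silyloxyalkyne; 9 3-({[tert-butyl(dimethyl)silyl]oxy}methyl)cyclobut-2-en-1-one
Product: 49 5-({[tert-butyl(dimethyl)silyl]oxy}methyl)-2-[(1S,2R)-1-(3,5-dimethoxyphenyl)-2-methoxy-2-Q-ethyl]-3-{[tri(propan-2-yl)silyl]oxy}phenol, via vinylketene 45 (not isolated), via vinylcyclobutenone 46 (not isolated), via dienylketene 47 (not isolated), via cyclohexadienone 48 (not isolated)
Conditions: 9 (2 equiv), toluene, 80 °C, then 110 °C
Reagents that add atoms: none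
Why: Heating opens 9 by 4π-electrocyclic cleavage of its C1–C4 bond to vinylketene 45, whose ketene C=C adds to the silyloxyalkyne in a [2+2] cycloaddition that forms C3a–C4 and C7a–C7 and gives 46; a second 4π opening gives dienylketene 47. Ring B then closes by thermal disrotatory 6π-electrocyclisation of 47 between the ketene carbon (C4) and the terminal methylene (C5), and cyclohexadienone 48 tautomerises to phenol 49. The closest known reaction type is the Danheiser benzannulation of 3-substituted cyclobutenones with triisopropylsilyloxyalkynes to resorcinol monosilyl ethers, and the step asks for nothing beyond it. No stereocentre is created; C3 (propargylic, then benzylic) and C2, C2', C3' are spectators under neutral, aprotic heating. The only selectivity needed is regiochemical and polarity supplies it: the alkyne carbon β to the silyloxy oxygen, the one bearing the C3 arm, is the nucleophilic terminus and bonds to the ketene carbonyl carbon, so the C4 hydroxyl and the C7a silyloxy group flank C3a and the silyloxymethyl group of 9 ends on C6, para to C3a. The aryl ethers, the dihydrobenzofuran and the C2 methyl ether offer no acidic or electrophilic site that would intercept the ketene.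

Step 23
Reactants: 49
Product: 50 2-[(1S,2R)-1-(3,5-dimethoxyphenyl)-2-methoxy-2-Q-ethyl]-5-(hydroxymethyl)benzene-1,3-diol
Conditions: n-Bu4NF, THF, 0 °C → rt; aq NH4Cl
Reagents that add atoms: none
Why: Fluoride removes the aryl triisopropylsilyl and the primary tert-butyldimethylsilyl ether, after which the two ring B hydroxyls are related by the C3a–C6 axis and need no differentiation.

Step 24
Reactants: 50
Product: 52 (2S,3S)-3-(3,5-dimethoxyphenyl)-6-(hydroxymethyl)-2-Q-2,3-dihydro-1-benzofuran-4-ol, via benzylic cation 51 (not isolated)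
Conditions: CF3CO2H, CH2Cl2/MeCN, −20 → 0 °C
Reagents that add atoms: none
Why: Acid ionises the C2 methyl ether (SN1; cation 51 is stabilised by O1' ortho and the C4' methoxy group para), either ring B phenol closes O1–C2 5-exo to the same product, and C2 is set trans to ring D on C3 by the same kinetic preference and acid-reversible equilibration as in step 14, while the primary benzylic alcohol, meta to both oxygens, does not ionise.

Step 25
Reactants: 52
Product: 53 (2S,3S)-3-(3,5-dimethoxyphenyl)-4-hydroxy-2-Q-2,3-dihydro-1-benzofuran-6-carbaldehyde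
Conditions: MnO2 (activated, excess), EtOAc, rt
Reagents that add atoms: none
Why: MnO2 oxidises the benzylic alcohol selectively to the aldehyde under neutral heterogeneous conditions that should spare the phenol and the acid-labile dihydrofurans.

Step 26
Reactants: 53; 54 diethyl [(4-methoxyphenyl)methyl]phosphonate
Product: 56 (2S,3S)-3-(3,5-dimethoxyphenyl)-6-[(E)-2-(4-methoxyphenyl)ethenyl]-2-Q-2,3-dihydro-1-benzofuran-4-ol, via phosphonate carbanion 55 (not isolated)
Conditions: KOt-Bu (3.5 equiv), THF/DMF, 0 °C → rt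
Reagents that add atoms: none
Why: Horner–Wadsworth–Emmons olefination with a benzylic phosphonate anion gives the (E)-stilbene as the usual outcome, the extra base covering the free C4 phenol, which is meta to the aldehyde and does not deactivate it.

Step 27
Reactants: 56
Product: 57 gnetumontanin B, (2S,3S)-2-[(2S,3S)-2-(2,4-dihydroxyphenyl)-3-(3,5-dihydroxyphenyl)-4-hydroxy-2,3-dihydro-1-benzofuran-7-yl]-3-(3,5-dihydroxyphenyl)-6-[(E)-2-(4-hydroxyphenyl)ethenyl]-2,3-dihydro-1-benzofuran-4-ol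
Conditions: BBr3 (excess), CH2Cl2, −78 °C → rt; MeOH, aq NaHCO3
Reagents that add atoms: none
Why: Boron tribromide cleaves all eight aryl methyl ethers by Lewis acid complexation and bromide attack on methyl; a dihydrofuran C–O bond that opens should reclose to the more stable trans ring, and the (E)-stilbene is expected to tolerate the reagent.

**Compound list**

1 | 3,5-dimethoxyphenylacetic acid | COc1cc(CC(=O)O)cc(OC)c1 | starting material
2 | (R)-4-benzyl-1,3-oxazolidin-2-one | O=C1OC[C@@H](Cc2ccccc2)N1 | starting material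
3 | mixed anhydride of 1 with pivalic acid (formed in the flask) | COc1cc(CC(=O)OC(=O)C(C)(C)C)cc(OC)c1 | intermediate
4 | (4R)-4-benzyl-3-[(3,5-dimethoxyphenyl)acetyl]-1,3-oxazolidin-2-one | COc1cc(CC(=O)N2C(=O)OC[C@H]2Cc2ccccc2)cc(OC)c1 | intermediate
5 | tert-butyldimethyl(prop-2-yn-1-yloxy)silane | C#CCO[Si](C)(C)C(C)(C)C | starting material
6 | trichloroacetyl chloride | ClC(=O)C(Cl)(Cl)Cl | starting material
7 | dichloroketene (formed in the flask) | O=C=C(Cl)Cl | intermediate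
8 | 4,4-dichloro-3-({[tert-butyl(dimethyl)silyl]oxy}methyl)cyclobut-2-en-1-one | O=C1C=C(CO[Si](C)(C)C(C)(C)C)C1(Cl)Cl | intermediate
9 | 3-({[tert-butyl(dimethyl)silyl]oxy}methyl)cyclobut-2-en-1-one | O=C1C=C(CO[Si](C)(C)C(C)(C)C)C1 | intermediate
10 | 3-oxocyclobutane-1-carboxylic acid | O=C1CC(C(=O)O)C1 | starting material
11 | 3-bromocyclobutan-1-one | O=C1CC(Br)C1 | intermediate
12 | cyclobut-2-en-1-one | O=C1C=CC1 | intermediate
13 | 2,4-dimethoxybenzaldehyde | COc1ccc(C=O)c(OC)c1 | starting material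
14 | dibutylboron (Z)-enolate of 4 (formed in the flask) | CCCCB(CCCC)O/C(N1C(=O)OC[C@H]1Cc1ccccc1)=C\c1cc(OC)cc(OC)c1 | intermediate
15 | dibutylboron aldolate of 16 (formed in the flask) | O=C(N1C(=O)OC[C@H]1Cc1ccccc1)[C@H](c1cc(OC)cc(OC)c1)[C@@H](OB(CCCC)CCCC)c1ccc(OC)cc1OC | intermediate
16 | (4R)-4-benzyl-3-[(2R,3R)-3-(2,4-dimethoxyphenyl)-2-(3,5-dimethoxyphenyl)-3-hydroxypropanoyl]-1,3-oxazolidin-2-one | O=C(N1C(=O)OC[C@H]1Cc1ccccc1)[C@H](c1cc(OC)cc(OC)c1)[C@@H](O)c1ccc(OC)cc1OC | intermediate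
17 | tert-butyldimethylsilyl ether of 16, (2R,3R) | O=C(N1C(=O)OC[C@H]1Cc1ccccc1)[C@H](c1cc(OC)cc(OC)c1)[C@@H](O[Si](C)(C)C(C)(C)C)c1ccc(OC)cc1OC | intermediate
18 | (2S,3R)-3-{[tert-butyl(dimethyl)silyl]oxy}-3-(2,4-dimethoxyphenyl)-2-(3,5-dimethoxyphenyl)propan-1-ol | OC[C@H](c1cc(OC)cc(OC)c1)[C@@H](O[Si](C)(C)C(C)(C)C)c1ccc(OC)cc1OC | intermediate
19 | (2R,3R)-3-{[tert-butyl(dimethyl)silyl]oxy}-3-(2,4-dimethoxyphenyl)-2-(3,5-dimethoxyphenyl)propanal | O=C[C@H](c1cc(OC)cc(OC)c1)[C@@H](O[Si](C)(C)C(C)(C)C)c1ccc(OC)cc1OC | intermediate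
20 | tert-butyl{[(1R,2R)-4,4-dibromo-1-(2,4-dimethoxyphenyl)-2-(3,5-dimethoxyphenyl)but-3-en-1-yl]oxy}dimethylsilane | BrC(Br)=C[C@H](c1cc(OC)cc(OC)c1)[C@@H](O[Si](C)(C)C(C)(C)C)c1ccc(OC)cc1OC | intermediate
21 | lithium acetylide from 20 (formed in the flask) | [Li]C#C[C@H](c1cc(OC)cc(OC)c1)[C@@H](O[Si](C)(C)C(C)(C)C)c1ccc(OC)cc1OC | intermediate
22 | lithium ynolate from 21 (formed in the flask) | [Li]OC#C[C@H](c1cc(OC)cc(OC)c1)[C@@H](O[Si](C)(C)C(C)(C)C)c1ccc(OC)cc1OC | intermediate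
23 | tert-butyl{[(1R,2S)-1-(2,4-dimethoxyphenyl)-2-(3,5-dimethoxyphenyl)-4-{[tri(propan-2-yl)silyl]oxy}but-3-yn-1-yl]oxy}dimethylsilane | CC(C)[Si](OC#C[C@H](c1cc(OC)cc(OC)c1)[C@@H](O[Si](C)(C)C(C)(C)C)c1ccc(OC)cc1OC)(C(C)C)C(C)C | intermediate
24 | buta-1,3-dien-1-one, vinylketene from 12 (formed in the flask) | O=C=CC=C | intermediate
25 | 4-ethenyl-3-(triisopropylsilyloxy)cyclobut-2-en-1-one carrying the arm of 23 on C2, C4 unassigned (formed in the flask) | C=CC1C(=O)C([C@H](c2cc(OC)cc(OC)c2)[C@@H](O[Si](C)(C)C(C)(C)C)c2ccc(OC)cc2OC)=C1O[Si](C(C)C)(C(C)C)C(C)C | intermediate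
26 | dienylketene from 25, ketene and vinyl termini cis (formed in the flask) | O=C=C([C@H](c1cc(OC)cc(OC)c1)[C@@H](O[Si](C)(C)C(C)(C)C)c1ccc(OC)cc1OC)/C(O[Si](C(C)C)(C(C)C)C(C)C)=C\C=C | intermediate
27 | cyclohexa-2,4-dien-1-one tautomer of 28 (formed in the flask) | O=C1CC=CC(O[Si](C(C)C)(C(C)C)C(C)C)=C1[C@H](c1cc(OC)cc(OC)c1)[C@@H](O[Si](C)(C)C(C)(C)C)c1ccc(OC)cc1OC | intermediate
28 | 2-[(1S,2R)-2-{[tert-butyl(dimethyl)silyl]oxy}-2-(2,4-dimethoxyphenyl)-1-(3,5-dimethoxyphenyl)ethyl]-3-{[tri(propan-2-yl)silyl]oxy}phenol | Oc1cccc(O[Si](C(C)C)(C(C)C)C(C)C)c1[C@H](c1cc(OC)cc(OC)c1)[C@@H](O[Si](C)(C)C(C)(C)C)c1ccc(OC)cc1OC | intermediate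
29 | 6-(hydroxymethyl) derivative of 28, as its magnesium salt (formed in the flask) | OCc1ccc(O[Si](C(C)C)(C(C)C)C(C)C)c([C@H](c2cc(OC)cc(OC)c2)[C@@H](O[Si](C)(C)C(C)(C)C)c2ccc(OC)cc2OC)c1O | intermediate
30 | 3-[(1S,2R)-2-{[tert-butyl(dimethyl)silyl]oxy}-2-(2,4-dimethoxyphenyl)-1-(3,5-dimethoxyphenyl)ethyl]-2-hydroxy-4-{[tri(propan-2-yl)silyl]oxy}benzaldehyde | O=Cc1ccc(O[Si](C(C)C)(C(C)C)C(C)C)c([C@H](c2cc(OC)cc(OC)c2)[C@@H](O[Si](C)(C)C(C)(C)C)c2ccc(OC)cc2OC)c1O | intermediate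
31 | 2,4-dimethoxybenzylic cation from 30 (formed in the flask) | O=Cc1ccc(O[Si](C(C)C)(C(C)C)C(C)C)c([C@H](c2cc(OC)cc(OC)c2)[CH+]c2ccc(OC)cc2OC)c1O | intermediate
32 | (2S,3S)-2-(2,4-dimethoxyphenyl)-3-(3,5-dimethoxyphenyl)-4-{[tri(propan-2-yl)silyl]oxy}-2,3-dihydro-1-benzofuran-7-carbaldehyde | O=Cc1ccc(O[Si](C(C)C)(C(C)C)C(C)C)c2c1O[C@H](c1ccc(OC)cc1OC)[C@H]2c1cc(OC)cc(OC)c1 | intermediate
33 | caesium 4-phenoxide from 32 (formed in the flask) | O=Cc1ccc([O-])c2c1O[C@H](c1ccc(OC)cc1OC)[C@H]2c1cc(OC)cc(OC)c1.[Cs+] | intermediate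
34 | (2S,3S)-2-(2,4-dimethoxyphenyl)-3-(3,5-dimethoxyphenyl)-4-methoxy-2,3-dihydro-1-benzofuran-7-carbaldehyde (Q–CHO) | O=Cc1ccc(OC)c2c1O[C@H](c1ccc(OC)cc1OC)[C@H]2c1cc(OC)cc(OC)c1 | intermediate
35 | diethylboron (Z)-enolate of 4 (formed in the flask) | CCB(CC)O/C(N1C(=O)OC[C@H]1Cc1ccccc1)=C\c1cc(OC)cc(OC)c1 | intermediate
36 | diethylboron aldolate of 37 (formed in the flask) | O=C(N1C(=O)OC[C@H]1Cc1ccccc1)[C@H](c1cc(OC)cc(OC)c1)[C@@H](OB(CC)CC)c1ccc(OC)c2c1O[C@H](c1ccc(OC)cc1OC)[C@H]2c1cc(OC)cc(OC)c1 | intermediate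
37 | (4R)-4-benzyl-3-[(2R,3R)-2-(3,5-dimethoxyphenyl)-3-hydroxy-3-Q-propanoyl]-1,3-oxazolidin-2-one | O=C(N1C(=O)OC[C@H]1Cc1ccccc1)[C@H](c1cc(OC)cc(OC)c1)[C@@H](O)c1ccc(OC)c2c1O[C@H](c1ccc(OC)cc1OC)[C@H]2c1cc(OC)cc(OC)c1 | intermediate
38 | (4R)-4-benzyl-3-[(2R,3R)-2-(3,5-dimethoxyphenyl)-3-methoxy-3-Q-propanoyl]-1,3-oxazolidin-2-one | O=C(N1C(=O)OC[C@H]1Cc1ccccc1)[C@H](c1cc(OC)cc(OC)c1)[C@@H](OC)c1ccc(OC)c2c1O[C@H](c1ccc(OC)cc1OC)[C@H]2c1cc(OC)cc(OC)c1 | intermediate
39 | (2S,3R)-2-(3,5-dimethoxyphenyl)-3-methoxy-3-Q-propan-1-ol | OC[C@H](c1cc(OC)cc(OC)c1)[C@@H](OC)c1ccc(OC)c2c1O[C@H](c1ccc(OC)cc1OC)[C@H]2c1cc(OC)cc(OC)c1 | intermediate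
40 | (2R,3R)-2-(3,5-dimethoxyphenyl)-3-methoxy-3-Q-propanal | O=C[C@H](c1cc(OC)cc(OC)c1)[C@@H](OC)c1ccc(OC)c2c1O[C@H](c1ccc(OC)cc1OC)[C@H]2c1cc(OC)cc(OC)c1 | intermediate
41 | (3R,4R)-1,1-dibromo-3-(3,5-dimethoxyphenyl)-4-methoxy-4-Q-but-1-ene | BrC(Br)=C[C@H](c1cc(OC)cc(OC)c1)[C@@H](OC)c1ccc(OC)c2c1O[C@H](c1ccc(OC)cc1OC)[C@H]2c1cc(OC)cc(OC)c1 | intermediate
42 | lithium acetylide from 41 (formed in the flask) | [Li]C#C[C@H](c1cc(OC)cc(OC)c1)[C@@H](OC)c1ccc(OC)c2c1O[C@H](c1ccc(OC)cc1OC)[C@H]2c1cc(OC)cc(OC)c1 | intermediate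
43 | lithium ynolate from 42 (formed in the flask) | [Li]OC#C[C@H](c1cc(OC)cc(OC)c1)[C@@H](OC)c1ccc(OC)c2c1O[C@H](c1ccc(OC)cc1OC)[C@H]2c1cc(OC)cc(OC)c1 | intermediate
44 | {[(3S,4R)-3-(3,5-dimethoxyphenyl)-4-methoxy-4-Q-but-1-yn-1-yl]oxy}tri(propan-2-yl)silane | CC(C)[Si](OC#C[C@H](c1cc(OC)cc(OC)c1)[C@@H](OC)c1ccc(OC)c2c1O[C@H](c1ccc(OC)cc1OC)[C@H]2c1cc(OC)cc(OC)c1)(C(C)C)C(C)C | intermediate
45 | 3-({[tert-butyl(dimethyl)silyl]oxy}methyl)buta-1,3-dien-1-one, vinylketene from 9 (formed in the flask) | O=C=CC(=C)CO[Si](C)(C)C(C)(C)C | intermediate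
46 | 4-(3-silyloxyprop-1-en-2-yl)-3-(triisopropylsilyloxy)cyclobut-2-en-1-one carrying the arm of 44 on C2, C4 unassigned (formed in the flask) | C=C(CO[Si](C)(C)C(C)(C)C)C1C(=O)C([C@H](c2cc(OC)cc(OC)c2)[C@@H](OC)c2ccc(OC)c3c2O[C@H](c2ccc(OC)cc2OC)[C@H]3c2cc(OC)cc(OC)c2)=C1O[Si](C(C)C)(C(C)C)C(C)C | intermediate
47 | dienylketene from 46, ketene and vinyl termini cis (formed in the flask) | O=C=C([C@H](c1cc(OC)cc(OC)c1)[C@@H](OC)c1ccc(OC)c2c1O[C@H](c1ccc(OC)cc1OC)[C@H]2c1cc(OC)cc(OC)c1)/C(O[Si](C(C)C)(C(C)C)C(C)C)=C\C(=C)CO[Si](C)(C)C(C)(C)C | intermediate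
48 | cyclohexa-2,4-dien-1-one tautomer of 49 (formed in the flask) | O=C1CC(CO[Si](C)(C)C(C)(C)C)=CC(O[Si](C(C)C)(C(C)C)C(C)C)=C1[C@H](c1cc(OC)cc(OC)c1)[C@@H](OC)c1ccc(OC)c2c1O[C@H](c1ccc(OC)cc1OC)[C@H]2c1cc(OC)cc(OC)c1 | intermediate
49 | 5-({[tert-butyl(dimethyl)silyl]oxy}methyl)-2-[(1S,2R)-1-(3,5-dimethoxyphenyl)-2-methoxy-2-Q-ethyl]-3-{[tri(propan-2-yl)silyl]oxy}phenol | Oc1cc(CO[Si](C)(C)C(C)(C)C)cc(O[Si](C(C)C)(C(C)C)C(C)C)c1[C@H](c1cc(OC)cc(OC)c1)[C@@H](OC)c1ccc(OC)c2c1O[C@H](c1ccc(OC)cc1OC)[C@H]2c1cc(OC)cc(OC)c1 | intermediate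
50 | 2-[(1S,2R)-1-(3,5-dimethoxyphenyl)-2-methoxy-2-Q-ethyl]-5-(hydroxymethyl)benzene-1,3-diol | Oc1cc(CO)cc(O)c1[C@H](c1cc(OC)cc(OC)c1)[C@@H](OC)c1ccc(OC)c2c1O[C@H](c1ccc(OC)cc1OC)[C@H]2c1cc(OC)cc(OC)c1 | intermediate
51 | C2 benzylic cation from 50 (formed in the flask) | Oc1cc(CO)cc(O)c1[C@H](c1cc(OC)cc(OC)c1)[CH+]c1ccc(OC)c2c1O[C@H](c1ccc(OC)cc1OC)[C@H]2c1cc(OC)cc(OC)c1 | intermediate
52 | (2S,3S)-3-(3,5-dimethoxyphenyl)-6-(hydroxymethyl)-2-Q-2,3-dihydro-1-benzofuran-4-ol | OCc1cc(O)c2c(c1)O[C@H](c1ccc(OC)c3c1O[C@H](c1ccc(OC)cc1OC)[C@H]3c1cc(OC)cc(OC)c1)[C@H]2c1cc(OC)cc(OC)c1 | intermediate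
53 | (2S,3S)-3-(3,5-dimethoxyphenyl)-4-hydroxy-2-Q-2,3-dihydro-1-benzofuran-6-carbaldehyde | O=Cc1cc(O)c2c(c1)O[C@H](c1ccc(OC)c3c1O[C@H](c1ccc(OC)cc1OC)[C@H]3c1cc(OC)cc(OC)c1)[C@H]2c1cc(OC)cc(OC)c1 | intermediate
54 | diethyl [(4-methoxyphenyl)methyl]phosphonate | CCOP(=O)(Cc1ccc(OC)cc1)OCC | starting material
55 | potassium carbanion of 54 (formed in the flask) | CCOP(=O)([CH-]c1ccc(OC)cc1)OCC.[K+] | intermediate
56 | (2S,3S)-3-(3,5-dimethoxyphenyl)-6-[(E)-2-(4-methoxyphenyl)ethenyl]-2-Q-2,3-dihydro-1-benzofuran-4-ol | COc1ccc(/C=C/c2cc(O)c3c(c2)O[C@H](c2ccc(OC)c4c2O[C@H](c2ccc(OC)cc2OC)[C@H]4c2cc(OC)cc(OC)c2)[C@H]3c2cc(OC)cc(OC)c2)cc1 | intermediate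
57 | gnetumontanin B | Oc1ccc(/C=C/c2cc(O)c3c(c2)O[C@H](c2ccc(O)c4c2O[C@H](c2ccc(O)cc2O)[C@H]4c2cc(O)cc(O)c2)[C@H]3c2cc(O)cc(O)c2)cc1 | target

**Count and risks**

Total steps: 27. Longest linear sequence: 23 steps (steps 1 and 6–27, from acid 1).

Steps most likely to fail:

1. Step 22. The [2+2] addition of vinylketene 45 to the alkyne, which carries a fully substituted propargylic carbon, may be slower than dimerisation of the ketene and thermal decomposition of 9, and prolonged heating may let the new phenol ionise the C2 methyl ether. The fallback sets out from 44 and comes back at 49: the same vinylketene is generated at room temperature by photochemical Wolff rearrangement (the diazo ketone variant of the benzannulation), so no cyclobutenone has to survive the heating. 3-(Hydroxymethyl)but-3-en-2-one F1 (Baylis–Hillman adduct of but-3-en-2-one and formaldehyde) would be silylated (t-BuMe2SiCl, imidazole, DMF) to 3-({[tert-butyl(dimethyl)silyl]oxy}methyl)but-3-en-2-one F2. Detrifluoroacetylative diazo transfer (LiN(SiMe3)2, CF3CO2CH2CF3, THF, −78 °C; MsN3, Et3N, MeCN/H2O) would give 1-diazo-3-({[tert-butyl(dimethyl)silyl]oxy}methyl)but-3-en-2-one F3. Irradiation of F3 with 44 (300 nm, ClCH2CH2Cl, rt), followed by brief warming to 80 °C to finish the electrocyclic steps, should give 49 through 45–48.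

2. Step 27. Lewis acid opening of the two dihydrofuran rings may release benzylic cations that alkylate the electron-rich stilbene, and eight ether cleavages in one operation may stall or lead to oligomerisation. The fallback sets out from 53 and comes back at 57: the ethers are cleaved before the stilbene exists and the phenols are carried as silyl ethers. BBr3 (CH2Cl2, −78 °C → rt) on 53 would give the octaphenol aldehyde F4, and t-BuMe2SiCl/imidazole/DMF its octakis(tert-butyldimethylsilyl) ether F5. Horner–Wadsworth–Emmons olefination with diethyl {[4-({[tert-butyl(dimethyl)silyl]oxy})phenyl]methyl}phosphonate F6 (NaN(SiMe3)2, THF, 0 °C) would give the nonakis(silyl) (E)-stilbene F7, and n-Bu4NF/AcOH in THF would release 57 under nearly neutral conditions.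

3. Step 21. Excess base may remove the propargylic C3–H (loss of configuration or β-elimination of methoxide), and oxygen transfer to the hindered acetylide may be slow enough for the silyl triflate to silylate carbon instead. The fallback sets out from 38 and comes back at 44 without aldehyde 40, dibromoalkene 41 or an acetylide. LiOH/H2O2 (THF/H2O, 0 °C) would cleave 38 to (2R,3R)-2-(3,5-dimethoxyphenyl)-3-methoxy-3-Q-propanoic acid F8, and Me3SiCHN2 (MeOH/toluene) would give its methyl ester F9. Kowalski homologation follows: LiCHBr2 (from CH2Br2 and lithium 2,2,6,6-tetramethylpiperidide, THF, −78 °C) adds to the ester; LiN(SiMe3)2 and then n-BuLi (−78 → −20 °C) convert the resulting (3R,4R)-1,1-dibromo-3-(3,5-dimethoxyphenyl)-4-methoxy-4-Q-butan-2-one F10 (as its enolate) by Br/Li exchange and 1,2-shift of the C3 carbon with retention into lithium ynolate 43; i-Pr3SiOTf then gives 44.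

**Further compounds**

F1 | step 22 | 3-(hydroxymethyl)but-3-en-2-one | CC(=O)C(=C)CO
F2 | step 22 | 3-({[tert-butyl(dimethyl)silyl]oxy}methyl)but-3-en-2-one | CC(=O)C(=C)CO[Si](C)(C)C(C)(C)C
F3 | step 22 | 1-diazo-3-({[tert-butyl(dimethyl)silyl]oxy}methyl)but-3-en-2-one | [N-]=[N+]=CC(=O)C(=C)CO[Si](C)(C)C(C)(C)C
F4 | step 27 | (2S,3S)-2-[(2S,3S)-2-(2,4-dihydroxyphenyl)-3-(3,5-dihydroxyphenyl)-4-hydroxy-2,3-dihydro-1-benzofuran-7-yl]-3-(3,5-dihydroxyphenyl)-4-hydroxy-2,3-dihydro-1-benzofuran-6-carbaldehyde | O=Cc1cc(O)c2c(c1)O[C@H](c1ccc(O)c3c1O[C@H](c1ccc(O)cc1O)[C@H]3c1cc(O)cc(O)c1)[C@H]2c1cc(O)cc(O)c1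
F5 | step 27 | octakis(tert-butyldimethylsilyl) ether of F4 | O=Cc1cc(O[Si](C)(C)C(C)(C)C)c2c(c1)O[C@H](c1ccc(O[Si](C)(C)C(C)(C)C)c3c1O[C@H](c1ccc(O[Si](C)(C)C(C)(C)C)cc1O[Si](C)(C)C(C)(C)C)[C@H]3c1cc(O[Si](C)(C)C(C)(C)C)cc(O[Si](C)(C)C(C)(C)C)c1)[C@H]2c1cc(O[Si](C)(C)C(C)(C)C)cc(O[Si](C)(C)C(C)(C)C)c1
F6 | step 27 | diethyl {[4-({[tert-butyl(dimethyl)silyl]oxy})phenyl]methyl}phosphonate | CCOP(=O)(Cc1ccc(O[Si](C)(C)C(C)(C)C)cc1)OCC
F7 | step 27 | nonakis(tert-butyldimethylsilyl) ether of gnetumontanin B | CC(C)(C)[Si](C)(C)Oc1ccc(/C=C/c2cc(O[Si](C)(C)C(C)(C)C)c3c(c2)O[C@H](c2ccc(O[Si](C)(C)C(C)(C)C)c4c2O[C@H](c2ccc(O[Si](C)(C)C(C)(C)C)cc2O[Si](C)(C)C(C)(C)C)[C@H]4c2cc(O[Si](C)(C)C(C)(C)C)cc(O[Si](C)(C)C(C)(C)C)c2)[C@H]3c2cc(O[Si](C)(C)C(C)(C)C)cc(O[Si](C)(C)C(C)(C)C)c2)cc1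
F8 | step 21 | (2R,3R)-2-(3,5-dimethoxyphenyl)-3-methoxy-3-Q-propanoic acid | OC(=O)[C@H](c1cc(OC)cc(OC)c1)[C@@H](OC)c1ccc(OC)c2c1O[C@H](c1ccc(OC)cc1OC)[C@H]2c1cc(OC)cc(OC)c1
F9 | step 21 | methyl (2R,3R)-2-(3,5-dimethoxyphenyl)-3-methoxy-3-Q-propanoate | COC(=O)[C@H](c1cc(OC)cc(OC)c1)[C@@H](OC)c1ccc(OC)c2c1O[C@H](c1ccc(OC)cc1OC)[C@H]2c1cc(OC)cc(OC)c1
F10 | step 21 | (3R,4R)-1,1-dibromo-3-(3,5-dimethoxyphenyl)-4-methoxy-4-Q-butan-2-one | BrC(Br)C(=O)[C@H](c1cc(OC)cc(OC)c1)[C@@H](OC)c1ccc(OC)c2c1O[C@H](c1ccc(OC)cc1OC)[C@H]2c1cc(OC)cc(OC)c1
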